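(The readings come from a simulation with constants of no real substance; noise was put on by code.)

| flask | starting material | partner | remark | time |
|---|---|---|---|---|
| delta | 1 mM | 0.45 mM | run made earlier |  |
| eta | 1 mM | 0.68 mM | run made earlier |  |
| flask | 1.0 mM | 0.900 mM |  | 3.0 min |

| run | time / s | starting material / % | mono adduct / % | bis adduct / % |
|---|---|---|---|---|
| delta | 10.0 | 9.6 | 9.8 | 2.9 |
| delta | 15.0 | 6.8 | 9.2 | 3.5 |
| delta | 30.0 | 3.3 | 8.8 | 3.8 |
| delta | 50.0 | 1.7 | 8.7 | 4.3 |
| delta | 60.0 | 1.4 | 8.0 | 3.8 |
| delta | 80.0 | 1.4 | 8.5 | 4.5 |
| delta | 120 | 1.1 | 8.3 | 3.9 |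
| eta | 15.0 | 6.3 | 11.0 | 7.0 |
| eta | 30.0 | 3.6 | 10.8 | 7.4 |
| eta | 50.0 | 2.4 | 10.1 | 8.0 |
| eta | 60.0 | 1.2 | 10.1 | 8.2 |
| eta | 80.0 | 1.9 | 10.0 | 8.3 |
| eta | 90.0 | 1.4 | 10.1 | 8.2 |
| eta | 120 | 1.4 | 10.0 | 7.7 |

(standard deviation of a reading: 0.3 percentage points)

- percent here means starting material units held: one self-condensation product counts as two
- reactions considered so far: partner -> decomposed reagent; partner + triple product -> tetra adduct; partner + bis adduct -> triple product; starting material + partner -> mono adduct; partner + mono adduct -> bis adduct; 2 starting material -> self-condensation product; partner <-> dormant form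

- amount of starting material at 3.0 min, in percent of the starting material charged
- amount of mono adduct at 3.0 min, in percent of the starting material charged
- amount of bis adduct at 3.0 min, in percent of the starting material charged
- amount of triple product at 3.0 min, in percent of the starting material charged

You take over a flask whose slow part comes last: in the earlier runs the adducts form early, and what still creeps afterwards is starting material. In the eta run mono adduct read 10.1 % at 50.0 s and 10.0 % at 120 s, a step of 0.1 percentage points against a scatter of 0.3 points, so leave that part of the flask alone and expect little more adduct from waiting. The last readings of the delta run give 35.8 % and those of the eta run 37.4 %, so I take the capture share, the partner held in mono and bis adduct at the plateau per partner charged, bis counted twice, as 36.6 %. With c(partner) at 0.900 mM, my reckoning puts mono plus twice bis at 32.9 % of the starting material charged, without splitting them.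

The forecast expects 0.9 % starting material, 10 % mono adduct, 11.5 % bis adduct and 6 % triple product, holding of starting material that “self-condensation dominates its loss”.

The flask gives 0.616 %, 10.9 %, 11.6 % and 1.08 %, all within the tolerance.

    partner → decomposed reagent (k = 1.20 s⁻¹)
    partner + triple product → tetra adduct (k = 530 M⁻¹ s⁻¹)
    partner + bis adduct → triple product (k = 520 M⁻¹ s⁻¹)
    starting material + partner → mono adduct (k = 1100 M⁻¹ s⁻¹)
    partner + mono adduct → bis adduct (k = 2700 M⁻¹ s⁻¹)
    2 starting material → self-condensation product (k = 440 M⁻¹ s⁻¹)
    partner ⇌ dormant form (K = 7.90, k = 1.20 s⁻¹)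

The capture share of the asked flask is 38.0 %, and the neighbour flask with 0.23 mM of partner gives 35.6 %; in the neighbour flask with 3.6 mM of partner, bis adduct reaches 39.4 %, above the forecast's high end of 14.5 %. In the asked flask, the mono adduct step had half its turnover by 0.186 s and partner decomposition by 0.528 s; after 0.300 min partner, the limiting reagent for the adducts, stood at 0.389 % of its charge, with 0.0636 mM in the dormant form. Self-condensation, with 99.2 % of its turnover done at 1.50 min, ran on with partner at 0 %, while starting material went from 1.20 % at that time to 0.616 % at 3.00 min.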